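**Plan**

- **Numbering (labdane):** ring A is C1–C5 plus C10 and ring B is C5–C10. C18 (CH3) and C19 (CO2H) sit on C4, C20 on C10, C17 (=CH2) on C8, and the chain C11–C15 (C16 on C13) on C9. As drawn, the target is cis-fused, with H5, C18, C20 and C11 on one face and C19 on the other.
- **Retrosynthetic cuts, in order:** C8=C17 (methylenation), C9–C11 (enolate alkylation with a C11–C15 iodide), C8=O (allylic oxidation), C4–C5 ([3,3] shift), C19–O–C7 (lactonisation), C5=C6 and C9–C10 (aldol condensation, Michael addition), C3–C4 and C1–C10 (malonate alkylations).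
- **Enabling feature:** C19 hangs on quaternary C4, next to ring-fusion carbon C5 and on the C6 side of ring A. It can therefore be parked as the acyl carbon of an ester on a C7 oxygen. C4–C19–O–C7–C6–C5 is then a Claisen array, and ring A (C4, C3, C2, C1, C10, C5) closes when C4 passes from C19–O to C5.
- **Forward order:** acyclic C19–C4–C3–C2–C1–C10–C5 aldehyde ester, then ring B (cyclohexenone), then the ten-membered lactone bridging C7 and C10, then ring A by ring contraction, then the C8 ketone, the C11–C15 chain and finally C17.
- **Stereochemistry:** C10 comes from an amine-catalysed Michael addition and the temporary C7 centre from a CBS reduction. C4 and C5 are relayed from C7 and C10 in the key step. C9 comes from a kinetic convex-face alkylation and is kept by a non-basic methylenation. C13 comes from methyl hydrogen (R)-3-methylglutarate.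

Key step: step 8

Assumption: the (1R,2R) diamine–diacid catalyst pair of step 4 is taken to give the (S) configuration at C10; should the sense prove opposite, the (1S,2S) pair is used and nothing else changes.

**Step 1**
Reactants: 1 diethyl methylmalonate (2 equiv); 2 1,3-dibromopropane
Product: 4 tetraethyl heptane-2,2,6,6-tetracarboxylate, via bromo diester 3 (not isolated)
Conditions: NaOEt (2.1 equiv), EtOH, reflux
Reagents that add atoms: none
Why: Malonic ester alkylation, in which ethoxide deprotonates 1 and the carbanion displaces both primary bromides of 2 by SN2; bromide 3 has no acidic hydrogen left, so it cannot cyclise and can only take up a second molecule of 1.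

**Step 2**
Reactants: 4 tetraethyl heptane-2,2,6,6-tetracarboxylate
Product: 5 diethyl 2,6-dimethylheptanedioate (stereoisomer mixture)
Conditions: LiCl, H2O, DMSO, 170 °C
Reagents that add atoms: none
Why: Krapcho dealkoxycarbonylation, in which chloride dealkylates one ester of each fully substituted malonate and loss of CO2 with protonation leaves a 2-methyl ester at both ends; the two new stereocentres need no control because C10 is re-made in step 4 and C4 is erased in step 8.

**Step 3**
Reactants: 5 diethyl 2,6-dimethylheptanedioate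
Product: 6 ethyl 2,6-dimethyl-7-oxoheptanoate (stereoisomer mixture)
Conditions: DIBAL-H (1.0 equiv), CH2Cl2, −78 °C; aq. Rochelle salt
Reagents that add atoms: none
Why: Partial ester reduction with DIBAL-H, in which the aluminium hemiacetal of an α-branched ester survives at −78 °C and releases the aldehyde on work-up; one equivalent desymmetrises 5 statistically, and unreacted 5 is separated and recycled.

**Step 4**
Reactants: 6 ethyl 2,6-dimethyl-7-oxoheptanoate; 7 methyl vinyl ketone
Product: 9 ethyl 2-methyl-5-[(1S)-1-methyl-4-oxocyclohex-2-en-1-yl]pentanoate (C4 epimers), via keto aldehyde 8 (not isolated)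
Conditions: (1R,2R)-cyclohexane-1,2-diamine (30 mol %), (1R,2R)-cyclohexane-1,2-dicarboxylic acid (30 mol %), i-PrOH, rt; then p-TsOH·H2O (10 mol %), toluene, 80 °C
Reagents that add atoms: none
Why: Amine-catalysed Michael addition followed by aldol condensation (asymmetric Robinson-type annulation): the primary amine converts the α-branched aldehyde into its enamine and so erases the old C10 configuration, the chiral ammonium carboxylate pair steers methyl vinyl ketone to one enamine face to set quaternary C10 as (S), the methyl ketone of 8 condenses with the non-enolisable aldehyde to close ring B, and any shortfall in enantiomeric purity is removed in steps 5 and 7.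

**Step 5**
Reactants: 9 ethyl 2-methyl-5-[(1S)-1-methyl-4-oxocyclohex-2-en-1-yl]pentanoate
Product: 10 ethyl 5-[(1S,4R)-4-hydroxy-1-methylcyclohex-2-en-1-yl]-2-methylpentanoate (hydroxyl cis to the pentanoate chain; C4 epimers)
Conditions: (S)-2-methyl-CBS-oxazaborolidine (15 mol %), catecholborane, toluene, −78 °C; MeOH, then aq. NaHCO3
Reagents that add atoms: none
Why: Corey–Bakshi–Shibata reduction, in which the (S)-oxazaborolidine binds the ketone with the alkenyl arm as the large group and delivers hydride under reagent control to give the (R)-carbinol at C7; in the (10S) series this places the hydroxyl cis to the C1 chain, whereas any (10R) enone ends up as the trans diastereomer.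

**Step 6**
Reactants: 10 ethyl 5-[(1S,4R)-4-hydroxy-1-methylcyclohex-2-en-1-yl]-2-methylpentanoate
Product: 11 5-[(1S,4R)-4-hydroxy-1-methylcyclohex-2-en-1-yl]-2-methylpentanoic acid (C4 epimers)
Conditions: LiOH·H2O, THF–MeOH–H2O, 40 °C; 1 M HCl to pH 4, 0 °C
Reagents that add atoms: lithium hydroxide, [Li+].[OH-]
Why: Base hydrolysis (BAc2) of the ethyl ester frees the C19 acid; C7 and C10 are not affected and epimerisation at C4 is of no consequence.

**Step 7**
Reactants: 11 5-[(1S,4R)-4-hydroxy-1-methylcyclohex-2-en-1-yl]-2-methylpentanoic acid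
Product: 13 (1R,8S)-4,8-dimethyl-2-oxabicyclo[6.2.2]dodec-9-en-3-one (C19–O–C7 lactone; C4 epimers), via mixed anhydride 12 (not isolated)
Conditions: MNBA (2-methyl-6-nitrobenzoic anhydride), DMAP, CH2Cl2 (1 mM), syringe-pump addition of 11, rt
Reagents that add atoms: none
Why: Shiina macrolactonisation, in which MNBA gives mixed anhydride 12 and DMAP passes the acyl group to the C7 hydroxyl under high dilution; only the cis-1,4 isomer can span C7 and C10 with a six-atom bridge (cyclohexene as a boat), so trans material derived from the minor enantiomer stays behind as oligomer and the lactone should emerge as one enantiomer.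

**Step 8**
Reactants: 13 (1R,8S)-4,8-dimethyl-2-oxabicyclo[6.2.2]dodec-9-en-3-one
Product: 16 (1S,4aS,8aR)-1,4a-dimethyl-1,2,3,4,4a,5,6,8a-octahydronaphthalene-1-carboxylic acid (cis-fused; alkene C6=C7), via silyl ketene acetal 14 (not isolated), via trimethylsilyl ester 15 (not isolated)
Conditions: KHMDS, TMSCl, THF–toluene, −78 °C to rt, then 80 °C; 0.5 M HCl, THF, rt
Reagents that add atoms: none
Why: Proposed new method: KHMDS and TMSCl turn lactone 13 into ketene acetal 14, whose array C4=C19–O–C7–C6=C5 undergoes a concerted suprafacial [3,3] shift that forms C4–C5, breaks C7–O and moves the alkene to C6=C7, and mild acid then cleaves silyl ester 15 to acid 16. The closest known reaction type is the Ireland–Claisen ring contraction of macrocyclic allylic lactones by four atoms, which has not yet been run on a lactone that bridges the 1,4-positions of a cyclohexene. Ring A (C4, C3, C2, C1, C10, C5) closes as a six-membered carbocycle by transannular contraction of the ten-membered ring, helped by release of the strain of the medium ring and of the boat-shaped cyclohexene. C5 is controlled by C7 and C10, because C4 can reach the alkene only on the face from which the C7 oxygen departs, which is also the face of the C1 chain on C10, so that H5 ends up cis to C20. C4 is controlled by the tether, because C3 has to stay gauche or eclipsed to C10 about the new bond; two arrangements meet this demand, a chair in which the ring bonds C4–C3 and C19–O lie trans across C4=C19 and a boat in which they lie cis, and each delivers C19 to the C6 side of ring A and C18 to the H5 side, whatever the C4 configuration of 13 or the geometry of 14. The step needs silylation on oxygen to outrun loss of the allylic alkoxide after deprotonation and needs a single allyl terminus for C4, which the presence of TMSCl during deprotonation at −78 °C and the lone C5=C6–C7 unit secure.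

**Step 9**
Reactants: 16 (1S,4aS,8aR)-1,4a-dimethyl-1,2,3,4,4a,5,6,8a-octahydronaphthalene-1-carboxylic acid
Product: 17 benzyl (1S,4aS,8aR)-1,4a-dimethyl-1,2,3,4,4a,5,6,8a-octahydronaphthalene-1-carboxylate
Conditions: BnBr, K2CO3, DMF, rt
Reagents that add atoms: benzyl bromide, BrCc1ccccc1
Why: Carboxylate O-alkylation (SN2 on benzyl bromide) esterifies the hindered C19 acid without any attack at its carbonyl carbon, and the benzyl group will leave in the hydrogenation of step 14.

**Step 10**
Reactants: 17 benzyl (1S,4aS,8aR)-1,4a-dimethyl-1,2,3,4,4a,5,6,8a-octahydronaphthalene-1-carboxylate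
Product: 18 benzyl (1S,4aS,8aR)-1,4a-dimethyl-6-oxo-1,2,3,4,4a,5,6,8a-octahydronaphthalene-1-carboxylate (C6=C7–C8=O enone)
Conditions: CrO3, 3,5-dimethylpyrazole, CH2Cl2, −20 °C
Reagents that add atoms: chromium trioxide, O=[Cr](=O)=O
Why: Allylic oxidation with the CrO3–3,5-dimethylpyrazole complex: C8H2 is the only allylic methylene, the other allylic site C5 is a tertiary C–H buried between quaternary C4 and C10, and oxygen should be taken up at the open C8 end of the C6–C7–C8 allyl system rather than at C6 next to C5.

**Step 11**
Reactants: 19 methyl hydrogen (R)-3-methylglutarate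
Product: 20 methyl (R)-5-hydroxy-3-methylpentanoate
Conditions: BH3·SMe2, THF, −10 °C to rt; H2O
Reagents that add atoms: none
Why: Borane reduces the free carboxylic acid (future C11) much faster than the methyl ester, C13 is not involved, and the hydroxy ester is used at once to forestall lactonisation.

**Step 12**
Reactants: 20 methyl (R)-5-hydroxy-3-methylpentanoate
Product: 21 methyl (S)-5-iodo-3-methylpentanoate
Conditions: I2, PPh3, imidazole, CH2Cl2, 0 °C
Reagents that add atoms: iodine, [I][I]
Why: Appel-type iodination replaces the primary hydroxyl by SN2 at C11 under neutral conditions; the descriptor at C13 changes to (S) only because of the priority of iodine.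

**Step 13**
Reactants: 18 benzyl (1S,4aS,8aR)-1,4a-dimethyl-6-oxo-1,2,3,4,4a,5,6,8a-octahydronaphthalene-1-carboxylate; 21 methyl (S)-5-iodo-3-methylpentanoate
Product: 23 benzyl (1S,4aR,5S,8aR)-5-[(3R)-5-methoxy-3-methyl-5-oxopentyl]-1,4a-dimethyl-6-oxo-1,2,3,4,4a,5,6,8a-octahydronaphthalene-1-carboxylate (C11 cis to C20 and H5), via lithium dienolate 22 (not isolated)
Conditions: LDA, THF, −78 °C; 21, DMPU, −78 to −30 °C; AcOH quench at −78 °C
Reagents that add atoms: none
Why: Kinetic α′-deprotonation of the enone (C9 is its only enolisable α-carbon, and H5 at the γ-position is shielded by C4 and C10) gives cross-conjugated dienolate 22, which primary iodide 21 alkylates by SN2; C9 is set because the electrophile can approach only from the convex face that carries H5 and C20, anti to the pseudoaxial C10–C1 bond, the other face being covered by ring A and the C19 ester, and since this puts C11 axial on ring B (not the thermodynamic position) the mixture is quenched cold and base is avoided from here on.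

**Step 14**
Reactants: 23 benzyl (1S,4aR,5S,8aR)-5-[(3R)-5-methoxy-3-methyl-5-oxopentyl]-1,4a-dimethyl-6-oxo-1,2,3,4,4a,5,6,8a-octahydronaphthalene-1-carboxylate
Product: 24 (1S,4aR,5S,8aR)-5-[(3R)-5-methoxy-3-methyl-5-oxopentyl]-1,4a-dimethyl-6-oxodecahydronaphthalene-1-carboxylic acid
Conditions: H2 (1 atm), Pd/C, EtOAc, rt
Reagents that add atoms: none
Why: Heterogeneous hydrogenation saturates the C6=C7 enone alkene (no new stereocentre) and hydrogenolyses the benzyl ester in one operation under neutral conditions that leave the epimerisable C9, the ketone and the methyl ester alone.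

**Step 15**
Reactants: 24 (1S,4aR,5S,8aR)-5-[(3R)-5-methoxy-3-methyl-5-oxopentyl]-1,4a-dimethyl-6-oxodecahydronaphthalene-1-carboxylic acid
Product: 25 (1S,4aS,5R,8aR)-5-[(3R)-5-methoxy-3-methyl-5-oxopentyl]-1,4a-dimethyl-6-methylidenedecahydronaphthalene-1-carboxylic acid (CNP0260608.1)
Conditions: Zn, CH2Br2, TiCl4 (excess, pre-aged in THF at 5 °C), CH2Cl2, 0 °C to rt
Reagents that add atoms: dibromomethane, BrCBr
Why: Lombardo methylenation: the gem-dimetallic CH2 reagent made from Zn, CH2Br2 and TiCl4 is nucleophilic but not basic, a property known to carry α-epimerisable ketones through without loss of configuration, so C9 is kept, the C15 methyl ester is not attacked, and the C19 acid merely consumes reagent as its zinc carboxylate.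

**Compound list**

1 | diethyl methylmalonate | CCOC(=O)C(C)C(=O)OCC | starting material
2 | 1,3-dibromopropane | BrCCCBr | starting material
3 | bromo diester, diethyl 2-(3-bromopropyl)-2-methylmalonate (not isolated) | CCOC(=O)C(C)(CCCBr)C(=O)OCC | intermediate
4 | tetraethyl heptane-2,2,6,6-tetracarboxylate | CCOC(=O)C(C)(CCCC(C)(C(=O)OCC)C(=O)OCC)C(=O)OCC | intermediate
5 | diethyl 2,6-dimethylheptanedioate (stereoisomer mixture) | CCOC(=O)C(C)CCCC(C)C(=O)OCC | intermediate
6 | ethyl 2,6-dimethyl-7-oxoheptanoate (stereoisomer mixture) | CCOC(=O)C(C)CCCC(C)C=O | intermediate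
7 | methyl vinyl ketone | CC(=O)C=C | starting material
8 | keto aldehyde, ethyl (6S)-6-formyl-2,6-dimethyl-9-oxodecanoate (C4 epimers, not isolated) | CCOC(=O)C(C)CCC[C@@](C=O)(C)CCC(C)=O | intermediate
9 | ethyl 2-methyl-5-[(1S)-1-methyl-4-oxocyclohex-2-en-1-yl]pentanoate (C4 epimers) | CCOC(=O)C(C)CCC[C@@]1(C)CCC(=O)C=C1 | intermediate
10 | ethyl 5-[(1S,4R)-4-hydroxy-1-methylcyclohex-2-en-1-yl]-2-methylpentanoate (C4 epimers) | CCOC(=O)C(C)CCC[C@@]1(C)CC[C@@H](O)C=C1 | intermediate
11 | 5-[(1S,4R)-4-hydroxy-1-methylcyclohex-2-en-1-yl]-2-methylpentanoic acid (C4 epimers) | OC(=O)C(C)CCC[C@@]1(C)CC[C@@H](O)C=C1 | intermediate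
12 | mixed anhydride of 11 with 2-methyl-6-nitrobenzoic acid (not isolated) | Cc1cccc([N+](=O)[O-])c1C(=O)OC(=O)C(C)CCC[C@@]2(C)CC[C@@H](O)C=C2 | intermediate
13 | (1R,8S)-4,8-dimethyl-2-oxabicyclo[6.2.2]dodec-9-en-3-one (C4 epimers) | O=C1C(C)CCC[C@@]2(C)CC[C@@H](O1)C=C2 | intermediate
14 | silyl ketene acetal of 13 (C4=C19 geometry open, not isolated) | C[Si](C)(C)OC1=C(C)CCC[C@@]2(C)CC[C@@H](O1)C=C2 | intermediate
15 | trimethylsilyl ester of 16 (not isolated) | C1=C[C@@H]2[C@@](C)(CCC[C@]2(C)C(=O)O[Si](C)(C)C)CC1 | intermediate
16 | (1S,4aS,8aR)-1,4a-dimethyl-1,2,3,4,4a,5,6,8a-octahydronaphthalene-1-carboxylic acid | C1=C[C@@H]2[C@@](C)(CCC[C@]2(C)C(=O)O)CC1 | intermediate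
17 | benzyl ester of 16 | C1=C[C@@H]2[C@@](C)(CCC[C@]2(C)C(=O)OCc3ccccc3)CC1 | intermediate
18 | benzyl (1S,4aS,8aR)-1,4a-dimethyl-6-oxo-1,2,3,4,4a,5,6,8a-octahydronaphthalene-1-carboxylate | O=C1C=C[C@@H]2[C@@](C)(CCC[C@]2(C)C(=O)OCc3ccccc3)C1 | intermediate
19 | methyl hydrogen (R)-3-methylglutarate | OC(=O)C[C@@H](C)CC(=O)OC | starting material
20 | methyl (R)-5-hydroxy-3-methylpentanoate | OCC[C@@H](C)CC(=O)OC | intermediate
21 | methyl (S)-5-iodo-3-methylpentanoate | ICC[C@@H](C)CC(=O)OC | intermediate
22 | lithium dienolate of 18 (C8–O, C8=C9, C6=C7; not isolated) | [Li]OC=1C=C[C@@H]2[C@@](C)(CCC[C@]2(C)C(=O)OCc3ccccc3)C=1 | intermediate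
23 | benzyl (1S,4aR,5S,8aR)-5-[(3R)-5-methoxy-3-methyl-5-oxopentyl]-1,4a-dimethyl-6-oxo-1,2,3,4,4a,5,6,8a-octahydronaphthalene-1-carboxylate | O=C1C=C[C@@H]2[C@@](C)(CCC[C@]2(C)C(=O)OCc3ccccc3)[C@@H]1CC[C@@H](C)CC(=O)OC | intermediate
24 | (1S,4aR,5S,8aR)-5-[(3R)-5-methoxy-3-methyl-5-oxopentyl]-1,4a-dimethyl-6-oxodecahydronaphthalene-1-carboxylic acid | O=C1CC[C@@H]2[C@@](C)(CCC[C@]2(C)C(=O)O)[C@@H]1CC[C@@H](C)CC(=O)OC | intermediate
25 | (1S,4aS,5R,8aR)-5-[(3R)-5-methoxy-3-methyl-5-oxopentyl]-1,4a-dimethyl-6-methylidenedecahydronaphthalene-1-carboxylic acid | C=C1CC[C@@H]2[C@@](C)(CCC[C@]2(C)C(=O)O)[C@@H]1CC[C@@H](C)CC(=O)OC | target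

**Step count**

Total steps: 15. Longest linear sequence: 13 (steps 1–10 and 13–15).

**Steps most likely to fail**

**Step 8.** The bridged ketene acetal may be unable to bring C4 over C5. Ionisation of the allylic C7–O bond with elimination, or plain desilylation back to the lactone, would then overtake the rearrangement.

The fallback uses known chemistry, sets out from 11 and comes back at 17.
- Acid 11 is alkylated with BnBr and K2CO3 to benzyl hydroxy ester F1.
- ClCO2Me and pyridine convert F1 into allylic methyl carbonate F2.
- LDA and TMSCl at −78 °C give benzyl silyl ketene acetal F3.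
- Pd(PPh3)4 in THF at reflux then closes ring A by an intramolecular Tsuji–Trost allylation of the ketene silyl acetal.

Palladium ionises the carbonate on the face opposite to C7–O, and the released methoxide takes the silyl group. The tethered enolate attacks C5 anti to the metal, that is, on the face of the tether. This gives the cis-fused six-membered ring with the alkene at C6=C7. C4 is no longer fixed by a cyclic array here, so its epimers would have to be separated.

**Step 7.** Intermolecular acylation (oligomerisation) may outrun ring closure, because closure demands a boat cyclohexene and builds a medium ring.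

The fallback sets out from 9 and comes back at 13. It closes the alkyl–oxygen bond C7–O instead of the acyl–oxygen bond.
- (R)-2-Methyl-CBS-oxazaborolidine and catecholborane give trans hydroxy ester F4.
- LiOH gives trans hydroxy acid F5.
- A Mitsunobu lactonisation (PPh3, DIAD, toluene, high dilution) lets the free carboxylate displace the activated C7 oxygen from the face of the tether, with inversion.

Material of the wrong C10 configuration is again unable to cyclise.

**Step 13.** Slow substitution at C9, which is flanked by quaternary C10, may let proton transfer, O-alkylation and epimerisation compete. Facial selectivity may also be insufficient.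

The fallback sets out from 18 and 20 and comes back at 24.
- Alcohol 20 is oxidised with Dess–Martin periodinane to methyl (R)-3-methyl-5-oxopentanoate F6.
- Dienolate 22 adds to F6 at −78 °C (aldol addition, a far faster bond formation) to give β-hydroxy ketone F7.
- MsCl and Et3N give mesylate F8, and DBU eliminates it to alkylidene dienone F9 (C9=C11).
- Luche reduction (NaBH4, CeCl3·7H2O, MeOH) from the convex face gives dienol F10, with the C8 hydroxyl on the C19 face. Its epimer is separable and can be re-oxidised.
- Hydroxyl-directed hydrogenation with [Ir(cod)(PCy3)(py)]PF6 and H2 in CH2Cl2 saturates C6=C7 and C9=C11 and delivers H9 syn to the hydroxyl, giving hydroxy ester F11.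
- Dess–Martin oxidation gives keto benzyl ester F12, and hydrogenolysis (H2, Pd/C, EtOAc) gives 24.

**Further compounds**

F1 | step 8 | benzyl hydroxy ester, benzyl 5-[(1S,4R)-4-hydroxy-1-methylcyclohex-2-en-1-yl]-2-methylpentanoate | O=C(OCc1ccccc1)C(C)CCC[C@@]2(C)CC[C@@H](O)C=C2
F2 | step 8 | allylic methyl carbonate of F1 | O=C(OCc1ccccc1)C(C)CCC[C@@]2(C)CC[C@@H](OC(=O)OC)C=C2
F3 | step 8 | benzyl silyl ketene acetal of F2 | C[Si](C)(C)OC(OCc1ccccc1)=C(C)CCC[C@@]2(C)CC[C@@H](OC(=O)OC)C=C2
F4 | step 7 | trans hydroxy ester, ethyl 5-[(1S,4S)-4-hydroxy-1-methylcyclohex-2-en-1-yl]-2-methylpentanoate | CCOC(=O)C(C)CCC[C@@]1(C)CC[C@H](O)C=C1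
F5 | step 7 | trans hydroxy acid, 5-[(1S,4S)-4-hydroxy-1-methylcyclohex-2-en-1-yl]-2-methylpentanoic acid | OC(=O)C(C)CCC[C@@]1(C)CC[C@H](O)C=C1
F6 | step 13 | methyl (R)-3-methyl-5-oxopentanoate | O=CC[C@@H](C)CC(=O)OC
F7 | step 13 | β-hydroxy ketone (aldol of 18 and F6, C11 carbinol) | O=C1C=C[C@@H]2[C@@](C)(CCC[C@]2(C)C(=O)OCc3ccccc3)C1C(O)C[C@@H](C)CC(=O)OC
F8 | step 13 | mesylate of F7 | O=C1C=C[C@@H]2[C@@](C)(CCC[C@]2(C)C(=O)OCc3ccccc3)C1C(OS(C)(=O)=O)C[C@@H](C)CC(=O)OC
F9 | step 13 | alkylidene dienone (C6=C7, C8=O, C9=C11) | O=C1C=C[C@@H]2[C@@](C)(CCC[C@]2(C)C(=O)OCc3ccccc3)C1=CC[C@@H](C)CC(=O)OC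
F10 | step 13 | dienol (C8 hydroxyl on the C19 face) | O[C@H]1C=C[C@@H]2[C@@](C)(CCC[C@]2(C)C(=O)OCc3ccccc3)C1=CC[C@@H](C)CC(=O)OC
F11 | step 13 | hydroxy ester (saturated, H9 syn to the C8 hydroxyl) | O[C@H]1CC[C@@H]2[C@@](C)(CCC[C@]2(C)C(=O)OCc3ccccc3)[C@@H]1CC[C@@H](C)CC(=O)OC
F12 | step 13 | keto benzyl ester (benzyl ester of 24) | O=C1CC[C@@H]2[C@@](C)(CCC[C@]2(C)C(=O)OCc3ccccc3)[C@@H]1CC[C@@H](C)CC(=O)OC
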